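**Retrosynthetic overview**
- The E-styryl arm is made last: Mizoroki–Heck coupling of a terminal vinyl group on the quaternary carbon with 8-iodo-7-methoxycoumarin; the vinyl group comes from an aldehyde by Wittig methylenation.
- The aldehyde comes from a ring-contracting Claisen [3,3] rearrangement of a 2-[(E)-2-arylethenyl]-2,5-dimethyl-3,4-dihydro-2H-pyran. This step forms the cyclohexene ring and both stereocentres by chirality transfer from the tertiary ether carbon.
- That dihydropyran comes from a Heck coupling of 6-bromo-7-methoxycoumarin with (R)-2-ethenyl-2,5-dimethyl-3,4-dihydro-2H-pyran, which is made from (R)-(−)-linalool (ozonolysis/oxidation, MeLi, methoxymethylenation, cyclisation). The linalool carbinol is the only stereocentre bought.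
- Ring order: the two coumarin rings first, then the dihydropyran ring, then the cyclohexene ring in the Claisen step.

Assumption: (R)-(−)-linalool is used at the enantiomeric purity supplied (lots of ≥97% ee are assumed); the ee of the target cannot exceed it.

**Step 1**
Reactants: 1 (R)-(−)-linalool, (3R)-3,7-dimethylocta-1,6-dien-3-ol
Product: 4 (5R)-5-ethenyl-5-methyloxolan-2-one, via hydroperoxy lactol 2 (not isolated), via lactol 3 (not isolated)
Conditions: O3, CH2Cl2, −78 °C (Sudan Red 7B end point); PPh3, −78 °C → rt; then TEMPO (10 mol%), PhI(OAc)2, rt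
Reagents that add atoms: ozone, [O-][O+]=O
Why: Ozonolysis cleaves the electron-rich trisubstituted alkene much faster than the vinyl group, the tertiary OH traps the carbonyl oxide, PPh3 reduces the hydroperoxide to the lactol and TEMPO/PhI(OAc)2 oxidises it to the lactone without touching the bought stereocentre.

**Step 2**
Reactants: 4 (5R)-5-ethenyl-5-methyloxolan-2-one
Product: 5 (5R)-5-hydroxy-5-methylhept-6-en-2-one
Conditions: MeLi (1.05 equiv), Et2O/THF, −78 °C; AcOH quench at −78 °C
Reagents that add atoms: methyllithium, [Li]C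
Why: Nucleophilic acyl addition of MeLi to the γ-lactone stops at the tetrahedral lithium alkoxide at −78 °C, so the methyl ketone appears only on quench and is not attacked a second time.

**Step 3**
Reactants: 5 (5R)-5-hydroxy-5-methylhept-6-en-2-one
Product: 6 (3R)-7-methoxy-3,6-dimethylhepta-1,6-dien-3-ol (E/Z mixture at the enol ether)
Conditions: Ph3P(CH2OMe)Cl (3 equiv), KOtBu (3 equiv), THF, 0 °C → rt
Reagents that add atoms: (methoxymethyl)triphenylphosphonium chloride, COC[P+](c1ccccc1)(c1ccccc1)c1ccccc1.[Cl-]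
Why: Wittig methoxymethylenation of the methyl ketone with excess ylide (one equivalent is buffered by the tertiary alkoxide) gives the enol ether, whose E/Z geometry is erased in the next step.

**Step 4**
Reactants: 6 (3R)-7-methoxy-3,6-dimethylhepta-1,6-dien-3-ol
Product: 8 (2R)-2-ethenyl-2,5-dimethyl-3,4-dihydro-2H-pyran, via cyclic methyl acetal 7 (not isolated)
Conditions: PPTS (5 mol%), toluene, rt 1 h, then reflux with slow distillation of the MeOH–toluene azeotrope; solid K2CO3 quench
Reagents that add atoms: none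
Why: Protonation of the enol ether and 6-exo capture of the oxocarbenium ion by the tertiary hydroxyl gives the cyclic acetal, which eliminates methanol under the same catalyst to the endocyclic enol ether (acetal exchange then elimination), with no bond to the stereocentre broken.

**Step 5**
Reactants: 9 5-bromo-2-hydroxy-4-methoxybenzaldehyde
Product: 11 6-bromo-7-methoxy-2H-chromen-2-one, via hydroxycinnamate ester 10 (not isolated)
Conditions: Ph3P=CHCO2Et (1.2 equiv), N,N-diethylaniline, reflux (215 °C), 4 h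
Reagents that add atoms: ethyl (triphenylphosphoranylidene)acetate, CCOC(=O)C=P(c1ccccc1)(c1ccccc1)c1ccccc1
Why: Wittig olefination gives the E-cinnamate, which isomerises and lactonises at this temperature to the coumarin (Wittig reaction followed by thermal cyclisation).

**Step 6**
Reactants: 8 (2R)-2-ethenyl-2,5-dimethyl-3,4-dihydro-2H-pyran; 11 6-bromo-7-methoxy-2H-chromen-2-one
Product: 12 6-{(E)-2-[(2R)-2,5-dimethyl-3,4-dihydro-2H-pyran-2-yl]ethenyl}-7-methoxy-2H-chromen-2-one
Conditions: Pd(OAc)2 (5 mol%), P(o-tol)3 (10 mol%), K2CO3, Bu4NBr, DMF, 100 °C, sealed tube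
Reagents that add atoms: none
Why: Mizoroki–Heck reaction in which the aryl–palladium species (from zerovalent palladium) adds to the terminal vinyl carbon; the neighbouring carbon is quaternary, so β-hydride elimination can only give the E-styrene, and the trisubstituted enol ether and the coumarin C3=C4 bond do not insert.

**Step 7**
Reactants: 12 6-{(E)-2-[(2R)-2,5-dimethyl-3,4-dihydro-2H-pyran-2-yl]ethenyl}-7-methoxy-2H-chromen-2-one
Product: 13 (1S,2S)-2-(7-methoxy-2-oxo-2H-chromen-6-yl)-1,4-dimethylcyclohex-3-ene-1-carbaldehyde (aryl and CHO cis)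
Conditions: degassed decalin (0.05 M), BHT (cat.), 200 °C, sealed base-washed tube, 8 h
Reagents that add atoms: none
Why: Claisen [3,3]-sigmatropic rearrangement of the 2-alkenyl-dihydropyran through the ring-enforced boat transition state forms the new C–C bond on the face from which the C–O bond leaves, so the (R) ether carbon fixes both new stereocentres (the E alkene puts the aryl group cis to CHO and trans to the methyl) as it becomes the sp2 ring carbon.

**Step 8**
Reactants: 13 (1S,2S)-2-(7-methoxy-2-oxo-2H-chromen-6-yl)-1,4-dimethylcyclohex-3-ene-1-carbaldehyde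
Product: 14 6-[(1R,6R)-6-ethenyl-3,6-dimethylcyclohex-2-en-1-yl]-7-methoxy-2H-chromen-2-one
Conditions: Ph3PCH3Br (1.2 equiv), KOtBu (1.15 equiv), THF, 0 °C; add 13 at −78 °C → 0 °C
Reagents that add atoms: methyltriphenylphosphonium bromide, C[P+](c1ccccc1)(c1ccccc1)c1ccccc1.[Br-]
Why: Wittig methylenation of the non-enolisable aldehyde, which is far more electrophilic than the coumarin lactone at low temperature; neither stereocentre can epimerise (the descriptors change only because of CIP priorities).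

**Step 9**
Reactants: 15 7-hydroxy-2H-chromen-2-one (umbelliferone)
Product: 16 7-hydroxy-8-iodo-2H-chromen-2-one
Conditions: I2 (1.0 equiv), KI, 20% aq. NH3, 0 °C → rt
Reagents that add atoms: iodine, II
Why: Electrophilic aromatic iodination of the phenoxide goes to C8, the position ortho to the phenol and flanked by the ring oxygen, which is the most activated site of umbelliferone.

**Step 10**
Reactants: 16 7-hydroxy-8-iodo-2H-chromen-2-one
Product: 17 8-iodo-7-methoxy-2H-chromen-2-one
Conditions: MeI, K2CO3, acetone, reflux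
Reagents that add atoms: iodomethane, CI
Why: Williamson O-methylation of the phenoxide.

**Step 11**
Reactants: 14 6-[(1R,6R)-6-ethenyl-3,6-dimethylcyclohex-2-en-1-yl]-7-methoxy-2H-chromen-2-one; 17 8-iodo-7-methoxy-2H-chromen-2-one
Product: 18 7-methoxy-6-{(1R,6R)-6-[(E)-2-(7-methoxy-2-oxo-2H-chromen-8-yl)ethenyl]-3,6-dimethylcyclohex-2-en-1-yl}-2H-chromen-2-one (CNP0287121.3)
Conditions: Pd(OAc)2 (10 mol%), Bu4NCl, NaHCO3, DMF, 90 °C
Reagents that add atoms: none
Why: Mizoroki–Heck coupling of the aryl iodide with the terminal vinyl group; the quaternary neighbour allows β-hydride elimination only toward the new benzylic carbon, giving the E alkene, and the two stereocentres are not involved.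

**Compound list**
1 | (R)-(−)-linalool, (3R)-3,7-dimethylocta-1,6-dien-3-ol | C=C[C@](C)(O)CCC=C(C)C | starting material
2 | (5R)-5-ethenyl-2-hydroperoxy-5-methyloxolane (anomer mixture) | C=C[C@@]1(C)CCC(OO)O1 | intermediate
3 | (5R)-5-ethenyl-5-methyloxolan-2-ol (anomer mixture) | C=C[C@@]1(C)CCC(O)O1 | intermediate
4 | (5R)-5-ethenyl-5-methyloxolan-2-one | C=C[C@@]1(C)CCC(=O)O1 | intermediate
5 | (5R)-5-hydroxy-5-methylhept-6-en-2-one | C=C[C@](C)(O)CCC(C)=O | intermediate
6 | (3R)-7-methoxy-3,6-dimethylhepta-1,6-dien-3-ol (E/Z mixture) | C=C[C@](C)(O)CCC(C)=COC | intermediate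
7 | (6R)-6-ethenyl-2-methoxy-3,6-dimethyloxane (mixture at C2 and C3) | C=C[C@@]1(C)CCC(C)C(OC)O1 | intermediate
8 | (2R)-2-ethenyl-2,5-dimethyl-3,4-dihydro-2H-pyran | C=C[C@@]1(C)CCC(C)=CO1 | intermediate
9 | 5-bromo-2-hydroxy-4-methoxybenzaldehyde | COc1cc(O)c(C=O)cc1Br | starting material
10 | ethyl (E)-3-(5-bromo-2-hydroxy-4-methoxyphenyl)prop-2-enoate | CCOC(=O)/C=C/c1cc(Br)c(OC)cc1O | intermediate
11 | 6-bromo-7-methoxy-2H-chromen-2-one | COc1cc2oc(=O)ccc2cc1Br | intermediate
12 | 6-{(E)-2-[(2R)-2,5-dimethyl-3,4-dihydro-2H-pyran-2-yl]ethenyl}-7-methoxy-2H-chromen-2-one | COc1cc2oc(=O)ccc2cc1/C=C/[C@@]1(C)CCC(C)=CO1 | intermediate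
13 | (1S,2S)-2-(7-methoxy-2-oxo-2H-chromen-6-yl)-1,4-dimethylcyclohex-3-ene-1-carbaldehyde | COc1cc2oc(=O)ccc2cc1[C@@H]1C=C(C)CC[C@]1(C)C=O | intermediate
14 | 6-[(1R,6R)-6-ethenyl-3,6-dimethylcyclohex-2-en-1-yl]-7-methoxy-2H-chromen-2-one | COc1cc2oc(=O)ccc2cc1[C@@H]1C=C(C)CC[C@]1(C)C=C | intermediate
15 | 7-hydroxy-2H-chromen-2-one (umbelliferone) | Oc1ccc2ccc(=O)oc2c1 | starting material
16 | 7-hydroxy-8-iodo-2H-chromen-2-one | Oc1ccc2ccc(=O)oc2c1I | intermediate
17 | 8-iodo-7-methoxy-2H-chromen-2-one | COc1ccc2ccc(=O)oc2c1I | intermediate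
18 | 7-methoxy-6-{(1R,6R)-6-[(E)-2-(7-methoxy-2-oxo-2H-chromen-8-yl)ethenyl]-3,6-dimethylcyclohex-2-en-1-yl}-2H-chromen-2-one | COc1cc2oc(=O)ccc2cc1[C@@H]1C=C(C)CC[C@]1(C)/C=C/c1c(OC)ccc2ccc(=O)oc12 | target

**Step count**
Total steps: 11.
Longest linear sequence: 8 steps (1 → 4 → 5 → 6 → 8 → 12 → 13 → 14 → 18; steps 1, 2, 3, 4, 6, 7, 8 and 11).

**Steps most likely to fail, with fallbacks**

Step 4 (cyclisation and loss of methanol). The acid needed to expel methanol may also ionise the tertiary allylic C–O bond, which would erode the ee, and 8 is volatile. The fallback sets out from 6 and avoids acid in the elimination. Hydrolyse the enol ether with 0.1 M HCl in THF/H2O at rt to the lactol (6R)-6-ethenyl-3,6-dimethyloxan-2-ol F1. Then dehydrate it under basic conditions (MsCl, Et3N, CH2Cl2, 0 °C → reflux) through the anomeric mesylate (6R)-6-ethenyl-3,6-dimethyloxan-2-yl methanesulfonate F2, which eliminates in the flask. This comes back to the route at 8.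

Step 7 (thermal Claisen ring contraction). The boat transition state places the aryl group over the ring methyl, so the reaction may need temperatures at which ionisation or decomposition competes. The fallback runs the same [3,3] shift at the lactone oxidation level, where it proceeds near 100 °C. It sets out from 8 and comes back to the route at 13:
- Oxidise the enol ether of 8 with pyridinium chlorochromate (C5H5NH)[CrO3Cl] and NaOAc in CH2Cl2 to the lactone (6R)-6-ethenyl-3,6-dimethyloxan-2-one F3.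
- Couple F3 with 11 under the conditions of step 6 to give (6R)-6-[(E)-2-(7-methoxy-2-oxo-2H-chromen-6-yl)ethenyl]-3,6-dimethyloxan-2-one F4.
- Treat F4 with LiN(SiMe3)2 and premixed Me3SiCl/Et3N in THF at −78 °C to form the silyl ketene acetal 7-methoxy-6-{(E)-2-[(2R)-2,5-dimethyl-6-(trimethylsilyloxy)-3,4-dihydro-2H-pyran-2-yl]ethenyl}-2H-chromen-2-one F5.
- Warm F5 in toluene to 100 °C (Ireland–Claisen ring contraction through the same boat transition state) to give trimethylsilyl (1S,2S)-2-(7-methoxy-2-oxo-2H-chromen-6-yl)-1,4-dimethylcyclohex-3-ene-1-carboxylate F6.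
- Aqueous work-up gives (1S,2S)-2-(7-methoxy-2-oxo-2H-chromen-6-yl)-1,4-dimethylcyclohex-3-ene-1-carboxylic acid F7.
- Convert F7 with (COCl)2 and catalytic DMF into (1S,2S)-2-(7-methoxy-2-oxo-2H-chromen-6-yl)-1,4-dimethylcyclohex-3-ene-1-carbonyl chloride F8, and reduce it with LiAlH(OtBu)3 in THF at −78 °C to aldehyde 13.

Step 11 (final Heck coupling). Both partners are hindered: the vinyl group sits on a quaternary carbon and the aryl iodide has two ortho substituents. The fallback replaces the Heck reaction by a Suzuki–Miyaura coupling; it sets out from 13 (so step 8 is skipped) and comes back at 18. Treat 13 with Cl2CHB(pin), CrCl2 and LiI in THF at rt (Takai-type boron olefination, E-selective) to give 7-methoxy-6-{(1R,6R)-3,6-dimethyl-6-[(E)-2-(4,4,5,5-tetramethyl-1,3,2-dioxaborolan-2-yl)ethenyl]cyclohex-2-en-1-yl}-2H-chromen-2-one F9. Couple F9 with 17 (PdCl2(dppf), K3PO4, dioxane/H2O, 80 °C, mildly acidic work-up) to give 18 with the alkene geometry retained.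

**Further compounds**
F1 | step 4 | (6R)-6-ethenyl-3,6-dimethyloxan-2-ol (diastereomer mixture) | C=C[C@@]1(C)CCC(C)C(O)O1
F2 | step 4 | (6R)-6-ethenyl-3,6-dimethyloxan-2-yl methanesulfonate | C=C[C@@]1(C)CCC(C)C(OS(C)(=O)=O)O1
F3 | step 7 | (6R)-6-ethenyl-3,6-dimethyloxan-2-one | C=C[C@@]1(C)CCC(C)C(=O)O1
F4 | step 7 | (6R)-6-[(E)-2-(7-methoxy-2-oxo-2H-chromen-6-yl)ethenyl]-3,6-dimethyloxan-2-one | COc1cc2oc(=O)ccc2cc1/C=C/[C@@]1(C)CCC(C)C(=O)O1
F5 | step 7 | 7-methoxy-6-{(E)-2-[(2R)-2,5-dimethyl-6-(trimethylsilyloxy)-3,4-dihydro-2H-pyran-2-yl]ethenyl}-2H-chromen-2-one | COc1cc2oc(=O)ccc2cc1/C=C/[C@@]1(C)CCC(C)=C(O[Si](C)(C)C)O1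
F6 | step 7 | trimethylsilyl (1S,2S)-2-(7-methoxy-2-oxo-2H-chromen-6-yl)-1,4-dimethylcyclohex-3-ene-1-carboxylate | COc1cc2oc(=O)ccc2cc1[C@@H]1C=C(C)CC[C@]1(C)C(=O)O[Si](C)(C)C
F7 | step 7 | (1S,2S)-2-(7-methoxy-2-oxo-2H-chromen-6-yl)-1,4-dimethylcyclohex-3-ene-1-carboxylic acid | COc1cc2oc(=O)ccc2cc1[C@@H]1C=C(C)CC[C@]1(C)C(=O)O
F8 | step 7 | (1S,2S)-2-(7-methoxy-2-oxo-2H-chromen-6-yl)-1,4-dimethylcyclohex-3-ene-1-carbonyl chloride | COc1cc2oc(=O)ccc2cc1[C@@H]1C=C(C)CC[C@]1(C)C(Cl)=O
F9 | step 11 | 7-methoxy-6-{(1R,6R)-3,6-dimethyl-6-[(E)-2-(4,4,5,5-tetramethyl-1,3,2-dioxaborolan-2-yl)ethenyl]cyclohex-2-en-1-yl}-2H-chromen-2-one | COc1cc2oc(=O)ccc2cc1[C@@H]1C=C(C)CC[C@]1(C)/C=C/B1OC(C)(C)C(C)(C)O1
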